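E, the product wanted, stops rising in the alder run near 24.4% of the Q charged, while Q goes on falling. All amounts below are fractions of the Q charged.

| flask | Q | D | temperature | remark | time |
|---|---|---|---|---|---|
| alder | 0.44 M | 6.6 mM | 15 °C | run made earlier |  |
| maple | 0.99 M | 6.6 mM | 37 °C | run made earlier |  |
| larch | 0.66 M | 3.3 mM | 15 °C | run made earlier |  |
| teal | 0.66 M | 6.6 mM | 5 °C |  | 6.0 h |
| green | 0.66 M | 6.6 mM | 25 °C |  | 6.0 h |
| violet | 0.66 M | 6.6 mM |  | at 5 °C until 4.0 h, from then on at 45 °C | 6.0 h |
| grey | 0.66 M | 6.6 mM | 45 °C |  | 6.0 h |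

- alder (time / h: E / %, Q / %): 0.200: 18.5, 78.3; 0.500: 23.8, 71.8; 1.00: 24.4, 67.9; 1.50: 24.4, 65.3; 2.50: 25.1, 61.1
- maple (time / min: E / %, Q / %): 8.00: 23.5, 63.1; 15.0: 20.7, 54.6; 25.0: 21.3, 47.2; 40.0: 17.0, 38.2; 50.0: 14.7, 31.2
- larch (time / h: E / %, Q / %): 0.200: 17.3, 80.9; 0.500: 25.6, 72.0; 1.00: 25.0, 66.3; 1.50: 23.4, 68.3; 2.50: 24.2, 64.0

(each reading ± 1 percentage point)

- which flask leads in amount of E, in percent of the Q charged ("all alike" within 1.5 percentage points) (teal / green / violet / grey / all alike)
- how much E is there at the end, in percent of the Q charged: teal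
- how much E is there at the end, in percent of the Q charged: green
- how much E is there at the end, in percent of the Q charged: violet
- how much E is there at the end, in percent of the Q charged: grey



1. In the alder run, E climbs at about 6.68 h⁻¹, read from its first reading, much faster than the pool Q+E shrinks, which is at 0.0456 h⁻¹. So Q and E can be reckoned as a pre-equilibrium inside a slowly draining pool.

2. The last alder and larch readings give a mean of 0.394 E per Q. This E-per-Q ratio is a reading with its scatter. It makes E the share 0.283 of the pool.

3. The maple pool shrinks at 0.907 h⁻¹, faster than the alder pool. Maple differs from alder in Q as well as in temperature, and this reckoning puts the whole rise on temperature. Spreading that rise evenly in the logarithm per degree gives 0.0117 h⁻¹ for teal, 0.177 h⁻¹ for green and 2.69 h⁻¹ for grey.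

4. Share times remaining pool gives E of 26.4% in teal and 9.75% in green.

5. The weak link is the hot drain. The lowest pool read is 45.9%, in the maple run, and by this estimate the grey pool would pass it after 0.289 h. The violet flask's 2.00 h at 45 °C is longer than that time. No reading lies below that pool, so the reforged estimate gives both hot flasks one range, from near nothing up to 13.0%. In this estimate teal leads either way.

The forecast also names teal, with 25%, 9%, 0.4% and 0.1% for teal, green, violet and grey. Of the grey pool it says “essentially gone”. The estimate above differs by keeping a range for the hot flasks.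

The flasks give 22.4%, 7.40%, 6.56% and 6.07% of E, and teal leads. Q in grey stands at 15.2% after 3.00 h and at 14.4% after 6.00 h, a fall of 0.80 percentage points. The ratio applied to that Q gives 5.69% of E, against 6.07%.

    2 D ⇌ J, settled at all times (K = 8200 L mol⁻¹, ΔH = −48.0 kJ mol⁻¹)
    Q ⇌ E (K = 0.380, k = 0.0990 min⁻¹, Ea = 96.0 kJ mol⁻¹, ΔH = 4.00 kJ mol⁻¹)
    Q + D ⇌ L + D, rate k3*[Q]*[D] forward; the back reaction follows from the equilibrium constant (K = 2.20, k = 1.60 L mol⁻¹ min⁻¹, Ea = 56.0 kJ mol⁻¹, ΔH = −2.00 kJ mol⁻¹)
    Q + D ⇌ X + D, rate k4*[Q]*[D] forward; the back reaction follows from the equilibrium constant (K = 7.40, k = 8.60 L mol⁻¹ min⁻¹, Ea = 66.0 kJ mol⁻¹, ΔH = −27.0 kJ mol⁻¹)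
    (constants at 25 °C)

A neighbour flask, like grey but at 20 °C, ends with 32% of its Q, so the ratio gives 12.6% of E. The computed amount is 11.9%.

The readings stem from a simulated flask from invented constants; scatter was added.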